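**Retrosynthetic overview**
1. The C6–acyl bond is cut last. C6 lies between the C5 and C7 phenol oxygens, so it is lithiated between two MOM ethers and acylated with a protected p-coumaric N-methoxy-N-methylamide.
2. The strategy rests on C3 of the dihydropyran ring: a carbinol carbon flanked by the quaternary C2 (gem-dimethyl, bound to O1) and the benzylic C4 methylene bound to ring A at C4a. C3 is therefore carried as a ketone and reduced under catalyst control.
3. The chroman-3-one is opened at C4–C4a. C4 becomes a diazo carbon, and its rhodium carbenoid is attacked by the ortho carbon of a symmetric 3,5-dioxygenated aryl ether.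
4. The hindered O1–C2 ether is made first, by O-alkylation of bis-MOM phloroglucinol with a bromoisobutyrate.
5. Ring order: ring A is bought as phloroglucinol, the pyran ring is closed in step 5, and ring B arrives with the coumaroyl unit in step 10.

Key step: step 5

Assumption: chroman numbering is used (O1, C2 gem-dimethyl, C3 carbinol, C4 methylene, acyl at C6); the given SMILES corresponds to 3R and an E enone.

**Step 1**
Reactants: 1 phloroglucinol
Product: 2 3,5-bis(methoxymethoxy)phenol
Conditions: MOMCl (2.0 equiv), i-Pr2NEt, DMF, 0 °C to rt; chromatography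
Reagents that add atoms: chloromethyl methyl ether, COCCl
Why: Phenol O-alkylation by an α-chloro ether on a threefold-symmetric triol, so two equivalents should give the bis-ether as the main statistical product, separable from the mono- and tris-ethers, which can be recycled.

**Step 2**
Reactants: 2 3,5-bis(methoxymethoxy)phenol; 3 ethyl 2-bromo-2-methylpropanoate
Product: 4 ethyl 2-[3,5-bis(methoxymethoxy)phenoxy]-2-methylpropanoate
Conditions: Cs2CO3, DMF, 60 °C
Reagents that add atoms: none
Why: Williamson-type O-alkylation of a phenoxide with an α-bromoisobutyrate, the standard entry to aryloxyisobutyrates, which forms the hindered O1–C2 ether before any ring is closed, with excess bromide compensating for elimination to methacrylate.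

**Step 3**
Reactants: 4 ethyl 2-[3,5-bis(methoxymethoxy)phenoxy]-2-methylpropanoate
Product: 5 2-[3,5-bis(methoxymethoxy)phenoxy]-2-methylpropanoic acid
Conditions: NaOH (2 M aq), EtOH, 60 °C; then cold 1 M HCl to pH 4
Reagents that add atoms: sodium hydroxide, [Na+].[OH-]
Why: Saponification of an ester without α-hydrogen under basic conditions that leave the MOM acetals untouched, with only a brief cold acidification to pH 4.

**Step 4**
Reactants: 5 2-[3,5-bis(methoxymethoxy)phenoxy]-2-methylpropanoic acid
Product: 7 1-diazo-3-[3,5-bis(methoxymethoxy)phenoxy]-3-methylbutan-2-one, via acid chloride 6 (not isolated)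
Conditions: 1-chloro-N,N,2-trimethylprop-1-en-1-amine, CH2Cl2, 0 °C to rt; then CH2N2, Et3N, Et2O, 0 °C
Reagents that add atoms: diazomethane, C=[N+]=[N-]
Why: Neutral acid chloride formation with an α-chloroenamine (no HCl is released, so the MOM ethers should survive) followed by acylation of diazomethane with triethylamine as HCl scavenger, which is safe here because the acid chloride has no α-hydrogen and cannot form a ketene.

**Step 5**
Reactants: 7 1-diazo-3-[3,5-bis(methoxymethoxy)phenoxy]-3-methylbutan-2-one
Product: 8 5,7-bis(methoxymethoxy)-2,2-dimethylchroman-3-one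
Conditions: Rh2(OAc)4 (1 mol %), CH2Cl2, 40 °C, slow addition of 7 at high dilution
Reagents that add atoms: none
Why: Dirhodium tetraacetate, a divalent rhodium carboxylate, should extrude N2 from 7 to give an electrophilic keto-carbenoid at the future C4, which the ring carbon ortho to the ether oxygen (future C4a) attacks; the arenium-type intermediate then rearomatises by proton transfer, forming C4–C4a. The closest known reaction type is the dirhodium-carboxylate-catalysed intramolecular aromatic substitution of α-aryloxy diazoketones to chroman-3-ones. The pyranone ring (O1–C2–C3–C4–C4a–C8a) closes in a six-membered exo-type mode, the rhodium leaving from outside the ring. No stereocentre is formed, since C3 remains a ketone. The step needs aromatic substitution to win over Buchner cyclopropanation with ring expansion, C–H insertion into the C2 methyl groups, oxonium ylide formation and carbene dimerisation. The attacked carbon is ortho or para to all three oxygen donors, the two ortho positions are equivalent so only one regioisomer can form, methyl insertion would give a strained cyclobutanone, and slow addition keeps the carbenoid concentration low.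

**Step 6**
Reactants: 8 5,7-bis(methoxymethoxy)-2,2-dimethylchroman-3-one
Product: 9 (3R)-5,7-bis(methoxymethoxy)-2,2-dimethylchroman-3-ol
Conditions: (S)-2-methyl-CBS-oxazaborolidine [(3aS)-1-methyl-3,3-diphenyltetrahydro-1H,3H-pyrrolo[1,2-c][1,3,2]oxazaborole, C18H20BNO] (10 mol %), BH3·SMe2, THF, −20 °C; MeOH quench
Reagents that add atoms: none
Why: Corey–Bakshi–Shibata reduction, in which the ketone should bind the catalyst boron through the lone pair on the side of the small C4 methylene with the quaternary C2 pointing away, so that hydride from the nitrogen-bound borane reaches the face giving the (3R)-carbinol, the same sense in which tert-alkyl methyl ketones give (R)-alcohols with the (S)-catalyst.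

**Step 7**
Reactants: 9 (3R)-5,7-bis(methoxymethoxy)-2,2-dimethylchroman-3-ol
Product: 10 tert-butyl{[(3R)-5,7-bis(methoxymethoxy)-2,2-dimethylchroman-3-yl]oxy}dimethylsilane
Conditions: TBSCl, imidazole, DMAP (cat.), DMF, 40 °C
Reagents that add atoms: tert-butyldimethylsilyl chloride, CC(C)(C)[Si](C)(C)Cl
Why: Imidazole-promoted silylation of the secondary alcohol removes the acidic proton before metalation and does not touch the C3–O bond, so the configuration is retained.

**Step 8**
Reactants: 11 p-coumaric acid
Product: 12 (E)-3-(4-hydroxyphenyl)-N-methoxy-N-methylprop-2-enamide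
Conditions: EDC·HCl, HOBt, MeNHOMe·HCl, i-Pr2NEt, DMF, 0 °C to rt
Reagents that add atoms: N,O-dimethylhydroxylamine hydrochloride, CNOC.Cl
Why: Carbodiimide/HOBt amide coupling in which the amine should outcompete the unprotected phenol for the active ester, leaving the E-alkene untouched.

**Step 9**
Reactants: 12 (E)-3-(4-hydroxyphenyl)-N-methoxy-N-methylprop-2-enamide
Product: 13 (E)-N-methoxy-3-[4-(methoxymethoxy)phenyl]-N-methylprop-2-enamide
Conditions: MOMCl, i-Pr2NEt, CH2Cl2, 0 °C to rt
Reagents that add atoms: chloromethyl methyl ether, COCCl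
Why: Phenol O-alkylation with an α-chloro ether masks the only acidic proton of the acyl donor with the same group used on ring A, so one final operation removes all of them.

**Step 10**
Reactants: 10 tert-butyl{[(3R)-5,7-bis(methoxymethoxy)-2,2-dimethylchroman-3-yl]oxy}dimethylsilane; 13 (E)-N-methoxy-3-[4-(methoxymethoxy)phenyl]-N-methylprop-2-enamide
Product: 15 (E)-1-[(3R)-3-(tert-butyldimethylsilyloxy)-5,7-bis(methoxymethoxy)-2,2-dimethylchroman-6-yl]-3-[4-(methoxymethoxy)phenyl]prop-2-en-1-one, via C6 aryllithium 14 (not isolated)
Conditions: n-BuLi, THF, 0 °C; then 13, −78 to 0 °C; aq NH4Cl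
Reagents that add atoms: none
Why: Directed ortho-metalation should occur at C6–H, which lies between two lithium-chelating MOM ethers, whereas C8–H has only one MOM ether and the hindered ring oxygen beside it; the aryllithium then adds to the amide carbonyl (Weinreb ketone synthesis), and the N-methoxy chelate holds the tetrahedral adduct until quench, so over-addition and loss of the E-alkene are not expected.

**Step 11**
Reactants: 15 (E)-1-[(3R)-3-(tert-butyldimethylsilyloxy)-5,7-bis(methoxymethoxy)-2,2-dimethylchroman-6-yl]-3-[4-(methoxymethoxy)phenyl]prop-2-en-1-one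
Product: 16 (E)-3-(4-hydroxyphenyl)-1-[(3R)-3,5,7-trihydroxy-2,2-dimethylchroman-6-yl]prop-2-en-1-one
Conditions: HCl (3 M aq)/MeOH, rt, stopped at full conversion
Reagents that add atoms: none
Why: Acid-catalysed methanolysis of the three aryl MOM acetals and of the silyl ether should proceed at room temperature without ionising the non-benzylic C3 carbinol or the tertiary aryl ether, and short exposure limits oxa-Michael closure of the freed phenols onto the enone.

**Compound list**
1 | phloroglucinol | Oc1cc(O)cc(O)c1 | starting material
2 | 3,5-bis(methoxymethoxy)phenol | COCOc1cc(O)cc(OCOC)c1 | intermediate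
3 | ethyl 2-bromo-2-methylpropanoate | CCOC(=O)C(C)(C)Br | starting material
4 | ethyl 2-[3,5-bis(methoxymethoxy)phenoxy]-2-methylpropanoate | CCOC(=O)C(C)(C)Oc1cc(OCOC)cc(OCOC)c1 | intermediate
5 | 2-[3,5-bis(methoxymethoxy)phenoxy]-2-methylpropanoic acid | CC(C)(Oc1cc(OCOC)cc(OCOC)c1)C(=O)O | intermediate
6 | 2-[3,5-bis(methoxymethoxy)phenoxy]-2-methylpropanoyl chloride | CC(C)(Oc1cc(OCOC)cc(OCOC)c1)C(=O)Cl | intermediate (not isolated)
7 | 1-diazo-3-[3,5-bis(methoxymethoxy)phenoxy]-3-methylbutan-2-one | COCOc1cc(OCOC)cc(OC(C)(C)C(=O)C=[N+]=[N-])c1 | intermediate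
8 | 5,7-bis(methoxymethoxy)-2,2-dimethylchroman-3-one | CC1(C)Oc2cc(OCOC)cc(OCOC)c2CC1=O | intermediate
9 | (3R)-5,7-bis(methoxymethoxy)-2,2-dimethylchroman-3-ol | CC1(C)Oc2cc(OCOC)cc(OCOC)c2C[C@H]1O | intermediate
10 | tert-butyl{[(3R)-5,7-bis(methoxymethoxy)-2,2-dimethylchroman-3-yl]oxy}dimethylsilane | CC1(C)Oc2cc(OCOC)cc(OCOC)c2C[C@H]1O[Si](C)(C)C(C)(C)C | intermediate
11 | p-coumaric acid, (E)-3-(4-hydroxyphenyl)prop-2-enoic acid | O=C(O)/C=C/c1ccc(O)cc1 | starting material
12 | (E)-3-(4-hydroxyphenyl)-N-methoxy-N-methylprop-2-enamide | CON(C)C(=O)/C=C/c1ccc(O)cc1 | intermediate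
13 | (E)-N-methoxy-3-[4-(methoxymethoxy)phenyl]-N-methylprop-2-enamide | CON(C)C(=O)/C=C/c1ccc(OCOC)cc1 | intermediate
14 | [(3R)-3-(tert-butyldimethylsilyloxy)-5,7-bis(methoxymethoxy)-2,2-dimethylchroman-6-yl]lithium | CC1(C)Oc2cc(OCOC)c([Li])c(OCOC)c2C[C@H]1O[Si](C)(C)C(C)(C)C | intermediate (not isolated)
15 | (E)-1-[(3R)-3-(tert-butyldimethylsilyloxy)-5,7-bis(methoxymethoxy)-2,2-dimethylchroman-6-yl]-3-[4-(methoxymethoxy)phenyl]prop-2-en-1-one | CC1(C)Oc2cc(OCOC)c(C(=O)/C=C/c3ccc(OCOC)cc3)c(OCOC)c2C[C@H]1O[Si](C)(C)C(C)(C)C | intermediate
16 | (E)-3-(4-hydroxyphenyl)-1-[(3R)-3,5,7-trihydroxy-2,2-dimethylchroman-6-yl]prop-2-en-1-one | CC1(C)Oc2cc(O)c(C(=O)/C=C/c3ccc(O)cc3)c(O)c2C[C@H]1O | target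

**Step count**
Total: 11 steps. Longest linear sequence: 9 steps (steps 1–7, 10, 11); steps 8–9 are a two-step side branch.

**Steps most likely to fail**

Step 5 (carbenoid ring closure). The carbenoid may add across the arene π-bond and ring-expand to a cycloheptatriene, dimerise, or be captured by an ether oxygen. The enolisable chromanone may also oxidise during isolation. The fallback avoids carbene chemistry and sets out from 2. O-Propargylation with 3-chloro-3-methylbut-1-yne (DBU, catalytic CuCl2, MeCN, 0 °C) should give 1-[(2-methylbut-3-yn-2-yl)oxy]-3,5-bis(methoxymethoxy)benzene F1. Heating F1 in xylene at 140 °C should effect aromatic Claisen rearrangement, hydrogen shift and electrocyclisation to 5,7-bis(methoxymethoxy)-2,2-dimethyl-2H-chromene F2; both ortho positions are equivalent. Hydroboration–oxidation (BH3·THF, then NaOH/H2O2) should place boron at C3, away from the electron-rich benzylic carbon, giving rac-5,7-bis(methoxymethoxy)-2,2-dimethylchroman-3-ol F3. Oxidation of F3 with Dess–Martin periodinane (NaHCO3, CH2Cl2) comes back to the route at 8, ahead of the asymmetric reduction.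

Step 10 (metalation and acylation). The hindered, doubly ortho-substituted aryllithium may act as a base towards the N-methoxy amide (N–O cleavage with loss of formaldehyde), or add in a conjugate sense to the enamide, so that conversion to the enone is poor. Some metalation at C8 is also possible and would be checked by a D2O quench of 14 before the amide is committed; the fallback does not cure that. The fallback sets out from 10 and builds the enone by condensation instead. Aryllithium 14 is trapped with the small, non-conjugated N-methoxy-N-methylacetamide to give 1-[(3R)-3-(tert-butyldimethylsilyloxy)-5,7-bis(methoxymethoxy)-2,2-dimethylchroman-6-yl]ethan-1-one F4. Separately, 4-hydroxybenzaldehyde with MOMCl and i-Pr2NEt gives 4-(methoxymethoxy)benzaldehyde F5. Claisen–Schmidt condensation of F4 with F5 (KOH, EtOH, rt) should give the E-enone and comes back to the route at 15.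

Step 11 (global deprotection). Under protic acid the freed 5- or 7-hydroxyl may close onto the enone (chalcone-to-flavanone isomerisation), or methanol may add to the enone, before the hindered silyl ether is fully cleaved. The fallback sets out from 15 and separates the two deprotections. TBAF in THF at rt, while all phenols are still masked, should give (E)-1-[(3R)-3-hydroxy-5,7-bis(methoxymethoxy)-2,2-dimethylchroman-6-yl]-3-[4-(methoxymethoxy)phenyl]prop-2-en-1-one F6. The aryl MOM ethers of F6 are then removed without protic acid by TMSOTf and 2,2'-bipyridyl in CH2Cl2 at 0 °C, which converts them to silyl ethers that hydrolyse on aqueous work-up, arriving at 16.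

**Further compounds**
F1 | step 5 | 1-[(2-methylbut-3-yn-2-yl)oxy]-3,5-bis(methoxymethoxy)benzene | C#CC(C)(C)Oc1cc(OCOC)cc(OCOC)c1
F2 | step 5 | 5,7-bis(methoxymethoxy)-2,2-dimethyl-2H-chromene | CC1(C)Oc2cc(OCOC)cc(OCOC)c2C=C1
F3 | step 5 | rac-5,7-bis(methoxymethoxy)-2,2-dimethylchroman-3-ol | CC1(C)Oc2cc(OCOC)cc(OCOC)c2CC1O
F4 | step 10 | 1-[(3R)-3-(tert-butyldimethylsilyloxy)-5,7-bis(methoxymethoxy)-2,2-dimethylchroman-6-yl]ethan-1-one | CC1(C)Oc2cc(OCOC)c(C(C)=O)c(OCOC)c2C[C@H]1O[Si](C)(C)C(C)(C)C
F5 | step 10 | 4-(methoxymethoxy)benzaldehyde | COCOc1ccc(C=O)cc1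
F6 | step 11 | (E)-1-[(3R)-3-hydroxy-5,7-bis(methoxymethoxy)-2,2-dimethylchroman-6-yl]-3-[4-(methoxymethoxy)phenyl]prop-2-en-1-one | CC1(C)Oc2cc(OCOC)c(C(=O)/C=C/c3ccc(OCOC)cc3)c(OCOC)c2C[C@H]1O
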